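The target is a 1,3-diarylpropane-1,3-dione, and everything rests on cutting the bond between the central CH2 and the carbonyl carbon attached to the 4-hydroxy-3-prenylphenyl ring (ring B). The key step, a crossed Claisen condensation, exploits this 1,3-dicarbonyl: the CH2 is the α-carbon of the ring-A aryl ketone, and the doubly activated CH2 of the product makes its enolate the thermodynamic sink. It joins the enolate of the complete ring-A methyl ketone (2-OMe, 3-prenyl, 4-OMOM) with a ring-B methyl benzoate whose phenol is masked as a 1,1-dimethylallyl ether; that ether later rearranges into the ortho C-prenyl phenol, so the protecting group becomes the substituent.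

Key step: step 8

Remark on the chemistry: the target has no stereocentre and no stereogenic double bond; the 1,3-diketones are written in the diketo form although they should exist largely as chelated enols.

Step 1
Reactants: 1 1-(2,4-dihydroxyphenyl)ethanone, 2 3-chloro-3-methylbut-1-yne
Product: 3 1-[2-hydroxy-4-(2-methylbut-3-yn-2-yloxy)phenyl]ethanone
Conditions: K2CO3, KI (cat.), CuI (cat.), acetone, reflux
Reagents that add atoms: none
Why: Copper-assisted propargylic etherification (Williamson-type O-alkylation) should take place only at the free 4-OH, because the 2-OH is locked in a hydrogen bond to the acetyl group.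

Step 2
Reactants: 3 1-[2-hydroxy-4-(2-methylbut-3-yn-2-yloxy)phenyl]ethanone
Product: 4 1-[2-hydroxy-4-(2-methylbut-3-en-2-yloxy)phenyl]ethanone
Conditions: H2 (1 atm), Lindlar catalyst, quinoline, EtOAc, rt
Reagents that add atoms: none
Why: Lindlar semihydrogenation should stop the terminal alkyne at the alkene on the poisoned palladium and leave the aryl ketone and the aryl ether untouched.

Step 3
Reactants: 4 1-[2-hydroxy-4-(2-methylbut-3-en-2-yloxy)phenyl]ethanone
Product: 6 1-[2,4-dihydroxy-3-(3-methylbut-2-en-1-yl)phenyl]ethanone, via ortho-dienone 5 (not isolated)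
Conditions: PhNEt2, 160–190 °C, Ar
Reagents that add atoms: none
Why: Aromatic Claisen rearrangement ([3,3] shift with allylic inversion) should turn the O-CMe2-CH=CH2 group into a linear C-prenyl group at C3 rather than C5, because the chelate between the 2-OH and the acetyl group fixes double-bond character in the C3–C4 bond, and dienone 5 then tautomerizes to the phenol.

Step 4
Reactants: 6 1-[2,4-dihydroxy-3-(3-methylbut-2-en-1-yl)phenyl]ethanone
Product: 7 1-[2-hydroxy-4-(methoxymethoxy)-3-(3-methylbut-2-en-1-yl)phenyl]ethanone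
Conditions: MOMCl, K2CO3, acetone, 0 °C to rt
Reagents that add atoms: chloromethyl methyl ether (MOMCl), COCCl
Why: Williamson-type O-alkylation should give the MOM acetal selectively at the 4-OH, since the 2-OH is chelated to the ketone and flanked by two substituents.

Step 5
Reactants: 7 1-[2-hydroxy-4-(methoxymethoxy)-3-(3-methylbut-2-en-1-yl)phenyl]ethanone
Product: 8 1-[2-methoxy-4-(methoxymethoxy)-3-(3-methylbut-2-en-1-yl)phenyl]ethanone
Conditions: MeI (excess), K2CO3, DMF, 40 °C
Reagents that add atoms: iodomethane, CI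
Why: Williamson O-methylation in a polar aprotic solvent should alkylate the one remaining, chelated phenol, while the MOM ether, the prenyl group and the ketone α-position are inert to carbonate.

Step 6
Reactants: 9 methyl 4-hydroxybenzoate, 2 3-chloro-3-methylbut-1-yne
Product: 10 methyl 4-(2-methylbut-3-yn-2-yloxy)benzoate
Conditions: K2CO3, KI (cat.), CuI (cat.), acetone, reflux
Reagents that add atoms: none
Why: The same copper-assisted propargylic etherification (Williamson-type) should work well with this acidic para-ester phenol, and the methyl ester is inert to carbonate in acetone.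

Step 7
Reactants: 10 methyl 4-(2-methylbut-3-yn-2-yloxy)benzoate
Product: 11 methyl 4-(2-methylbut-3-en-2-yloxy)benzoate
Conditions: H2 (1 atm), Lindlar catalyst, quinoline, EtOAc, rt
Reagents that add atoms: none
Why: Lindlar semihydrogenation should reduce the terminal alkyne to the vinyl group without touching the ester or the arene.

Step 8
Reactants: 8 1-[2-methoxy-4-(methoxymethoxy)-3-(3-methylbut-2-en-1-yl)phenyl]ethanone, 11 methyl 4-(2-methylbut-3-en-2-yloxy)benzoate
Product: 14 1-[2-methoxy-4-(methoxymethoxy)-3-(3-methylbut-2-en-1-yl)phenyl]-3-[4-(2-methylbut-3-en-2-yloxy)phenyl]propane-1,3-dione, via sodium enolate 12 (not isolated), via sodium diketonate 13 (not isolated)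
Conditions: NaH (3 equiv), THF, reflux, ketone 8 added slowly to NaH and ester 11 (1.3 equiv); then AcOH, 0 °C
Reagents that add atoms: none
Why: Crossed Claisen condensation (ketone enolate plus non-enolizable ester): NaH converts the methyl ketone 8 into sodium enolate 12, whose α-carbon adds to the ester carbonyl of 11, and the tetrahedral adduct expels methoxide to form the CH2–C(=O) bond between the ring-A ketone α-carbon and the ring-B acyl carbon. The new 1,3-diketone (pKa about 9) is deprotonated at once to sodium diketonate 13, which drives the otherwise reversible acyl transfer forward and shields the product from a second acylation until acetic acid releases 14. The closest known reaction type is the base-mediated ketone–ester condensation used for dibenzoylmethanes. No ring is closed and no stereocentre is formed. The step needs C-acylation in the cross sense rather than ketone self-aldol or O-acylation: ester 11 has no α-hydrogen, the ketone is added slowly so that free ketone stays scarce, aldol and O-acyl products revert under the equilibrating conditions, and neither the MOM ether, the 2-methoxy group nor the tertiary allyl ether offers an acidic hydrogen or a leaving group to the base.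

Step 9
Reactants: 14 1-[2-methoxy-4-(methoxymethoxy)-3-(3-methylbut-2-en-1-yl)phenyl]-3-[4-(2-methylbut-3-en-2-yloxy)phenyl]propane-1,3-dione
Product: 16 1-[4-hydroxy-3-(3-methylbut-2-en-1-yl)phenyl]-3-[2-methoxy-4-(methoxymethoxy)-3-(3-methylbut-2-en-1-yl)phenyl]propane-1,3-dione, via ortho-dienone 15 (not isolated)
Conditions: PhNEt2, 160–190 °C, Ar
Reagents that add atoms: none
Why: Aromatic Claisen rearrangement ([3,3] shift with allylic inversion) should deliver the linear prenyl group to one of the two equivalent ortho carbons of ring B and free the phenol after tautomerization of dienone 15, the tertiary allyl aryl ether being the only thermally reactive group in the basic amine solvent.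

Step 10
Reactants: 16 1-[4-hydroxy-3-(3-methylbut-2-en-1-yl)phenyl]-3-[2-methoxy-4-(methoxymethoxy)-3-(3-methylbut-2-en-1-yl)phenyl]propane-1,3-dione
Product: 17 1-[4-hydroxy-2-methoxy-3-(3-methylbut-2-en-1-yl)phenyl]-3-[4-hydroxy-3-(3-methylbut-2-en-1-yl)phenyl]propane-1,3-dione
Conditions: aq. HCl (3 M), MeOH, rt, quenched with NaHCO3 at full conversion
Reagents that add atoms: none
Why: Acid-catalysed methanolysis of the MOM acetal (acetal cleavage) should release the ring-A phenol, and dilute acid with short exposure at room temperature should keep the ortho-prenyl phenols from cyclizing.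

Compound list
1 | 1-(2,4-dihydroxyphenyl)ethanone (2,4-dihydroxyacetophenone) | CC(=O)c1ccc(O)cc1O | starting material
2 | 3-chloro-3-methylbut-1-yne | C#CC(C)(C)Cl | starting material
3 | 1-[2-hydroxy-4-(2-methylbut-3-yn-2-yloxy)phenyl]ethanone | CC(=O)c1ccc(OC(C)(C)C#C)cc1O | intermediate
4 | 1-[2-hydroxy-4-(2-methylbut-3-en-2-yloxy)phenyl]ethanone | CC(=O)c1ccc(OC(C)(C)C=C)cc1O | intermediate
5 | 4-acetyl-3-hydroxy-2-(3-methylbut-2-en-1-yl)cyclohexa-3,5-dien-1-one (ortho-dienone; racemic; not isolated) | CC(=O)C1=C(O)C(CC=C(C)C)C(=O)C=C1 | intermediate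
6 | 1-[2,4-dihydroxy-3-(3-methylbut-2-en-1-yl)phenyl]ethanone | CC(=O)c1ccc(O)c(CC=C(C)C)c1O | intermediate
7 | 1-[2-hydroxy-4-(methoxymethoxy)-3-(3-methylbut-2-en-1-yl)phenyl]ethanone | CC(=O)c1ccc(OCOC)c(CC=C(C)C)c1O | intermediate
8 | 1-[2-methoxy-4-(methoxymethoxy)-3-(3-methylbut-2-en-1-yl)phenyl]ethanone | CC(=O)c1ccc(OCOC)c(CC=C(C)C)c1OC | intermediate
9 | methyl 4-hydroxybenzoate | COC(=O)c1ccc(O)cc1 | starting material
10 | methyl 4-(2-methylbut-3-yn-2-yloxy)benzoate | COC(=O)c1ccc(OC(C)(C)C#C)cc1 | intermediate
11 | methyl 4-(2-methylbut-3-en-2-yloxy)benzoate | COC(=O)c1ccc(OC(C)(C)C=C)cc1 | intermediate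
12 | sodium 1-[2-methoxy-4-(methoxymethoxy)-3-(3-methylbut-2-en-1-yl)phenyl]ethen-1-olate (sodium enolate of 8; not isolated) | [Na+].[O-]C(=C)c1ccc(OCOC)c(CC=C(C)C)c1OC | intermediate
13 | sodium salt of diketone 14 (sodium diketonate, drawn as the C2 carbanion form; not isolated) | [Na+].COc1c(C(=O)[CH-]C(=O)c2ccc(OC(C)(C)C=C)cc2)ccc(OCOC)c1CC=C(C)C | intermediate
14 | 1-[2-methoxy-4-(methoxymethoxy)-3-(3-methylbut-2-en-1-yl)phenyl]-3-[4-(2-methylbut-3-en-2-yloxy)phenyl]propane-1,3-dione | COc1c(C(=O)CC(=O)c2ccc(OC(C)(C)C=C)cc2)ccc(OCOC)c1CC=C(C)C | intermediate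
15 | 1-[2-methoxy-4-(methoxymethoxy)-3-(3-methylbut-2-en-1-yl)phenyl]-3-[3-(3-methylbut-2-en-1-yl)-4-oxocyclohexa-1,5-dien-1-yl]propane-1,3-dione (ortho-dienone; racemic; not isolated) | COc1c(C(=O)CC(=O)C2=CC(CC=C(C)C)C(=O)C=C2)ccc(OCOC)c1CC=C(C)C | intermediate
16 | 1-[4-hydroxy-3-(3-methylbut-2-en-1-yl)phenyl]-3-[2-methoxy-4-(methoxymethoxy)-3-(3-methylbut-2-en-1-yl)phenyl]propane-1,3-dione | COc1c(C(=O)CC(=O)c2ccc(O)c(CC=C(C)C)c2)ccc(OCOC)c1CC=C(C)C | intermediate
17 | 1-[4-hydroxy-2-methoxy-3-(3-methylbut-2-en-1-yl)phenyl]-3-[4-hydroxy-3-(3-methylbut-2-en-1-yl)phenyl]propane-1,3-dione | COc1c(C(=O)CC(=O)c2ccc(O)c(CC=C(C)C)c2)ccc(O)c1CC=C(C)C | target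

Total step count: 10
Longest linear sequence: 8 steps (steps 1–5, 8, 9, 10, from 2,4-dihydroxyacetophenone)

Steps most likely to fail

1. Step 9. The [3,3] shift on the electron-poor, acylated ring B may be slow, so that the long heating needed lets the tertiary allyl ether ionize (loss of the C5 unit, 1,3-migration) or lets the enolized diketone degrade before rearrangement is complete. The fallback sets out from ester 11 and comes back to the route at target 17. The rearrangement would be moved to the small, robust ester: 11 would be heated in PhNEt2 to give methyl 4-hydroxy-3-(3-methylbut-2-en-1-yl)benzoate F1. Its phenol would be protected with MOMCl and K2CO3 in acetone to give methyl 4-(methoxymethoxy)-3-(3-methylbut-2-en-1-yl)benzoate F2. Condensation of F2 with ketone 8 (NaH, THF, reflux, then AcOH) should give 1-[2-methoxy-4-(methoxymethoxy)-3-(3-methylbut-2-en-1-yl)phenyl]-3-[4-(methoxymethoxy)-3-(3-methylbut-2-en-1-yl)phenyl]propane-1,3-dione F3, and both acetals would be removed under the conditions of step 10 to give 17.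

2. Step 10. Acid-catalysed cyclization of the two ortho-prenyl phenols to 2,2-dimethylchromans, or addition of methanol to the prenyl double bonds, may compete with acetal cleavage. The fallback sets out from 6 and comes back to the route at target 17; it replaces the acetal by a silyl ether that fluoride removes without acid. Selective silylation of the free 4-OH (TIPSCl, imidazole, DMF) should give 1-[2-hydroxy-3-(3-methylbut-2-en-1-yl)-4-(triisopropylsilyloxy)phenyl]ethanone F4. Methylation (MeI, K2CO3, acetone, reflux) should give 1-[2-methoxy-3-(3-methylbut-2-en-1-yl)-4-(triisopropylsilyloxy)phenyl]ethanone F5. Condensation with ester 11 as in step 8 should give 1-[2-methoxy-3-(3-methylbut-2-en-1-yl)-4-(triisopropylsilyloxy)phenyl]-3-[4-(2-methylbut-3-en-2-yloxy)phenyl]propane-1,3-dione F6. Thermal rearrangement as in step 9 should give 1-[4-hydroxy-3-(3-methylbut-2-en-1-yl)phenyl]-3-[2-methoxy-3-(3-methylbut-2-en-1-yl)-4-(triisopropylsilyloxy)phenyl]propane-1,3-dione F7, and TBAF buffered with AcOH in THF at 0 °C would release 17.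

3. Step 8. Self-aldol condensation of the ketone, slow acylation by the electron-rich ester and retro-Claisen cleavage by methoxide may erode the coupling. The fallback sets out from ester 11 (with ketone 8) and comes back to the route at 14; it forms the same C–C bond by a kinetic aldol addition followed by oxidation. Reduction of 11 with DIBAL-H (CH2Cl2, −78 °C) should give [4-(2-methylbut-3-en-2-yloxy)phenyl]methanol F8. Oxidation with MnO2 (CH2Cl2, rt) should give 4-(2-methylbut-3-en-2-yloxy)benzaldehyde F9. The lithium enolate of 8 (LDA, THF, −78 °C) would add to F9 to give racemic 3-hydroxy-1-[2-methoxy-4-(methoxymethoxy)-3-(3-methylbut-2-en-1-yl)phenyl]-3-[4-(2-methylbut-3-en-2-yloxy)phenyl]propan-1-one F10, and IBX (EtOAc, 70 °C) should oxidize it to 14.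

Further compounds
F1 | step 9 | methyl 4-hydroxy-3-(3-methylbut-2-en-1-yl)benzoate | COC(=O)c1ccc(O)c(CC=C(C)C)c1
F2 | step 9 | methyl 4-(methoxymethoxy)-3-(3-methylbut-2-en-1-yl)benzoate | COC(=O)c1ccc(OCOC)c(CC=C(C)C)c1
F3 | step 9 | 1-[2-methoxy-4-(methoxymethoxy)-3-(3-methylbut-2-en-1-yl)phenyl]-3-[4-(methoxymethoxy)-3-(3-methylbut-2-en-1-yl)phenyl]propane-1,3-dione | COc1c(C(=O)CC(=O)c2ccc(OCOC)c(CC=C(C)C)c2)ccc(OCOC)c1CC=C(C)C
F4 | step 10 | 1-[2-hydroxy-3-(3-methylbut-2-en-1-yl)-4-(triisopropylsilyloxy)phenyl]ethanone | CC(=O)c1ccc(O[Si](C(C)C)(C(C)C)C(C)C)c(CC=C(C)C)c1O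
F5 | step 10 | 1-[2-methoxy-3-(3-methylbut-2-en-1-yl)-4-(triisopropylsilyloxy)phenyl]ethanone | CC(=O)c1ccc(O[Si](C(C)C)(C(C)C)C(C)C)c(CC=C(C)C)c1OC
F6 | step 10 | 1-[2-methoxy-3-(3-methylbut-2-en-1-yl)-4-(triisopropylsilyloxy)phenyl]-3-[4-(2-methylbut-3-en-2-yloxy)phenyl]propane-1,3-dione | COc1c(C(=O)CC(=O)c2ccc(OC(C)(C)C=C)cc2)ccc(O[Si](C(C)C)(C(C)C)C(C)C)c1CC=C(C)C
F7 | step 10 | 1-[4-hydroxy-3-(3-methylbut-2-en-1-yl)phenyl]-3-[2-methoxy-3-(3-methylbut-2-en-1-yl)-4-(triisopropylsilyloxy)phenyl]propane-1,3-dione | COc1c(C(=O)CC(=O)c2ccc(O)c(CC=C(C)C)c2)ccc(O[Si](C(C)C)(C(C)C)C(C)C)c1CC=C(C)C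
F8 | step 8 | [4-(2-methylbut-3-en-2-yloxy)phenyl]methanol | OCc1ccc(OC(C)(C)C=C)cc1
F9 | step 8 | 4-(2-methylbut-3-en-2-yloxy)benzaldehyde | O=Cc1ccc(OC(C)(C)C=C)cc1
F10 | step 8 | 3-hydroxy-1-[2-methoxy-4-(methoxymethoxy)-3-(3-methylbut-2-en-1-yl)phenyl]-3-[4-(2-methylbut-3-en-2-yloxy)phenyl]propan-1-one (racemic) | COc1c(C(=O)CC(O)c2ccc(OC(C)(C)C=C)cc2)ccc(OCOC)c1CC=C(C)C
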